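**Plan**

- Retrosynthetic cuts: C4–C4a (acylation of ring A closes ring C), O1–C2 (aryl ether), C2–C3 (hydroxymethylation of an arylacetyl imide), the O2'–CMe2 bond of the dimethylpyran ring, and ring B itself across C1'–C2', C2'–C3', C4'–C5' and C5'–C6'.
- Enabling feature: ring B is a 1,2,3,4-tetrasubstituted resorcinol (carbon at C1', oxygen at C2', carbon at C3', oxygen at C4') in which O2' is the pyran oxygen and O4' a free phenol. A benzannulation that makes O2' from a ketene carbonyl (free OH) and O4' from an ynol silyl ether tells the two oxygens apart as the ring forms.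
- Forward order: ring B is built from two acyclic pieces (step 6), the dimethylpyran ring is closed on O2' (step 7), the two-carbon arm is oxidised to the arylacetic acid, and ring C is closed last onto ring A, which enters intact from phloroglucinol.
- Stereochemistry: the only stereocentre, C3 (R), is set by (S)-4-benzyloxazolidin-2-one in a titanium enolate hydroxymethylation (step 11) and carried through base-free closing steps.

Key step: step 6

Remark: primed locants refer to ring B (C1' is bonded to C3). C3 is an enolisable α-aryl ketone centre, and the route assumes it keeps its configuration under the acidic or buffered conditions of steps 15 and 16.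

**Route**

Step 1
Reactants: 1 propane-1,3-diol
Product: 2 3-[(tert-butyldimethylsilyl)oxy]propan-1-ol
Conditions: TBSCl (1 equiv), imidazole, 1 (4 equiv), CH2Cl2/THF, 0 °C to rt
Reagents that add atoms: tert-butyldimethylsilyl chloride, CC(C)(C)[Si](C)(C)Cl
Why: Statistical monosilylation (silyl ether formation) of a symmetric diol used in excess should keep the bis-silyl ether minor, and the surplus diol is removed by aqueous washing.

Step 2
Reactants: 2 3-[(tert-butyldimethylsilyl)oxy]propan-1-ol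
Product: 3 3-[(tert-butyldimethylsilyl)oxy]propanal
Conditions: TEMPO (cat.), PhI(OAc)2, CH2Cl2, rt
Reagents that add atoms: none
Why: Nitroxyl-catalysed oxidation of a primary alcohol stops at the aldehyde in the absence of water and uses no base that could cause β-elimination of the silyloxy group.

Step 3
Reactants: 3 3-[(tert-butyldimethylsilyl)oxy]propanal
Product: 4 (E)-6-[(tert-butyldimethylsilyl)oxy]hex-3-en-2-one
Conditions: Ph3P=CHC(O)CH3, CH2Cl2, 40 °C
Reagents that add atoms: 1-(triphenylphosphoranylidene)propan-2-one, CC(=O)C=P(c1ccccc1)(c1ccccc1)c1ccccc1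
Why: Wittig olefination with a stabilised acyl ylide should give the (E)-enone.

Step 4
Reactants: 4 (E)-6-[(tert-butyldimethylsilyl)oxy]hex-3-en-2-one
Product: 6 (E)-6-[(tert-butyldimethylsilyl)oxy]-1-diazohex-3-en-2-one, via trifluoroacetyl diketone 5 (not isolated)
Conditions: LiN(SiMe3)2, THF, −78 °C; CF3CO2CH2CF3; cold 5% aq. HCl work-up; then MsN3, Et3N, H2O (1 equiv), MeCN, rt
Reagents that add atoms: methanesulfonyl azide, CS(=O)(=O)N=[N+]=[N-]
Why: Deacylative Regitz diazo transfer, in which the kinetic methyl enolate is trifluoroacetylated and diketone 5 exchanges the trifluoroacetyl group for the diazo group, avoids the dipolar cycloaddition that spoils acid chloride/diazomethane routes to unsaturated diazoketones.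

Step 5
Reactants: 7 ethyl 4-methylpent-3-enoate
Product: 10 triisopropyl[(5-methylhex-4-en-1-yn-1-yl)oxy]silane, via dibromo ketone enolate 8 (not isolated), via lithium ynolate 9 (not isolated)
Conditions: CH2Br2, lithium 2,2,6,6-tetramethylpiperidide, THF, −78 °C; then LiN(SiMe3)2, then n-BuLi, −78 °C to rt; then i-Pr3SiCl, −78 °C to rt
Reagents that add atoms: dibromomethane, BrCBr; triisopropylsilyl chloride, CC(C)[Si](Cl)(C(C)C)C(C)C
Why: Kowalski ester homologation, in which LiCHBr2 adds to the ester and enolate 8 undergoes bromine–lithium exchange and a carbenoid 1,2-shift to ynolate 9, which the bulky silyl chloride should trap on oxygen.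

Step 6
Reactants: 6 (E)-6-[(tert-butyldimethylsilyl)oxy]-1-diazohex-3-en-2-one; 10 triisopropyl[(5-methylhex-4-en-1-yn-1-yl)oxy]silane
Product: 15 6-{2-[(tert-butyldimethylsilyl)oxy]ethyl}-2-(3-methylbut-2-en-1-yl)-3-[(triisopropylsilyl)oxy]phenol, via vinylketene 11 (not isolated), via vinylcyclobutenone 12 (not isolated), via dienylketene 13 (not isolated), via cyclohexadienone 14 (not isolated)
Conditions: hν (254 nm, quartz), 10 (1.2 equiv), ClCH2CH2Cl, rt; then 80 °C
Reagents that add atoms: none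
Why: Light expels N2 from 6 and the photo-Wolff 1,2-shift of the alkenyl group (forming C5'–C6') gives vinylketene 11, which the electron-rich siloxyalkyne traps in a polar (2+2) cycloaddition, its prenyl-bearing β-carbon bonding to the ketene carbonyl carbon (C2'–C3') and its oxygen-bearing carbon to the ketene α-carbon (C4'–C5'). Cyclobutenone 12 opens by a 4π electrocyclic reaction to dienylketene 13, which closes ring B by a thermal disrotatory 6π electrocyclisation (C1'–C2') to dienone 14 and tautomerises to phenol 15. The closest known reaction type is the Danheiser benzannulation of unsaturated α-diazoketones with siloxyalkynes, which gives resorcinol monosilyl ethers. No stereocentre is formed. The step needs regioselectivity in the (2+2) event and chemoselectivity for the alkyne over the prenyl olefin. Both follow from the polarisation of the ynol silyl ether, whose β-carbon is by far the most nucleophilic π-centre present, so the free hydroxyl should end up at C2', the silyl ether at C4' and the prenyl group between them at C3'.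

Step 7
Reactants: 15 6-{2-[(tert-butyldimethylsilyl)oxy]ethyl}-2-(3-methylbut-2-en-1-yl)-3-[(triisopropylsilyl)oxy]phenol
Product: 16 8-{2-[(tert-butyldimethylsilyl)oxy]ethyl}-2,2-dimethyl-5-[(triisopropylsilyl)oxy]-2H-chromene
Conditions: DDQ (1.1 equiv), 1,4-dioxane, 80 °C
Reagents that add atoms: none
Why: DDQ dehydrogenative cyclisation of an ortho-prenylphenol (hydride abstraction at the benzylic–allylic CH2, then oxa-6π electrocyclisation of the ortho-quinone methide) can engage only the free O2', so only the angular 2,2-dimethylchromene should form.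

Step 8
Reactants: 16 8-{2-[(tert-butyldimethylsilyl)oxy]ethyl}-2,2-dimethyl-5-[(triisopropylsilyl)oxy]-2H-chromene
Product: 17 2-{2,2-dimethyl-5-[(triisopropylsilyl)oxy]-2H-chromen-8-yl}ethan-1-ol
Conditions: PPTS (cat.), MeOH, rt to 40 °C
Reagents that add atoms: none
Why: Acid-catalysed methanolysis (selective desilylation) should cleave the primary alkyl TBS ether much faster than the hindered aryl TIPS ether and is too mild to add methanol to the chromene.

Step 9
Reactants: 17 2-{2,2-dimethyl-5-[(triisopropylsilyl)oxy]-2H-chromen-8-yl}ethan-1-ol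
Product: 19 2-{2,2-dimethyl-5-[(triisopropylsilyl)oxy]-2H-chromen-8-yl}acetic acid, via arylacetaldehyde 18 (not isolated)
Conditions: TEMPO (cat.), PhI(OAc)2 (2.2 equiv), MeCN/H2O (1:1), rt
Reagents that add atoms: water, O
Why: TEMPO-catalysed oxidation in aqueous acetonitrile takes the primary alcohol through aldehyde 18 and its hydrate to the acid and should leave the chromene olefin and the aryl silyl ether untouched.

Step 10
Reactants: 19 2-{2,2-dimethyl-5-[(triisopropylsilyl)oxy]-2H-chromen-8-yl}acetic acid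
Product: 21 (S)-4-benzyl-3-(2-{2,2-dimethyl-5-[(triisopropylsilyl)oxy]-2H-chromen-8-yl}acetyl)oxazolidin-2-one, via mixed pivalic anhydride 20 (not isolated)
Conditions: PivCl, Et3N, THF, −20 °C; then LiCl, (S)-4-benzyloxazolidin-2-one, −20 °C to rt
Reagents that add atoms: (S)-4-benzyloxazolidin-2-one, O=C1N[C@@H](Cc2ccccc2)CO1
Why: N-acylation of the Evans oxazolidinone through a mixed pivalic anhydride, whose hindered pivaloyl carbonyl directs attack to the arylacetyl carbonyl.

Step 11
Reactants: 21 (S)-4-benzyl-3-(2-{2,2-dimethyl-5-[(triisopropylsilyl)oxy]-2H-chromen-8-yl}acetyl)oxazolidin-2-one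
Product: 23 (S)-4-benzyl-3-[(R)-2-{2,2-dimethyl-5-[(triisopropylsilyl)oxy]-2H-chromen-8-yl}-3-hydroxypropanoyl]oxazolidin-2-one, via titanium enolate 22 (not isolated)
Conditions: TiCl4 (1.05 equiv), i-Pr2NEt (1.1 equiv), CH2Cl2, 0 °C; then s-trioxane (1 equiv), TiCl4 (1.05 equiv), 0 °C
Reagents that add atoms: 1,3,5-trioxane, C1OCOCO1
Why: Evans asymmetric hydroxymethylation, in which TiCl4-activated formaldehyde attacks the chelated (Z)-titanium enolate 22 on the face opposite the C4 benzyl group and so sets C3 as (R); the enolate is the strongest nucleophile present and should outcompete the chromene olefin and ring B for the electrophile.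

Step 12
Reactants: 24 phloroglucinol
Product: 25 3,5-bis[(triisopropylsilyl)oxy]phenol
Conditions: i-Pr3SiCl (2.0 equiv), imidazole, DMF, 0 °C to rt
Reagents that add atoms: triisopropylsilyl chloride, CC(C)[Si](Cl)(C(C)C)C(C)C
Why: Statistical silylation (silyl ether formation) of the symmetric triol with two equivalents of silyl chloride should give the bis-ether as the main fraction, separable from mono- and tris-ethers by chromatography.

Step 13
Reactants: 23 (S)-4-benzyl-3-[(R)-2-{2,2-dimethyl-5-[(triisopropylsilyl)oxy]-2H-chromen-8-yl}-3-hydroxypropanoyl]oxazolidin-2-one; 25 3,5-bis[(triisopropylsilyl)oxy]phenol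
Product: 26 (S)-4-benzyl-3-[(R)-3-{3,5-bis[(triisopropylsilyl)oxy]phenoxy}-2-{2,2-dimethyl-5-[(triisopropylsilyl)oxy]-2H-chromen-8-yl}propanoyl]oxazolidin-2-one
Conditions: PPh3, DIAD, toluene, 0 °C to rt
Reagents that add atoms: none
Why: Mitsunobu etherification of a primary alcohol with a phenol does not touch the stereocentre, and A(1,3) strain in the imide holds the C3–H bond in the carbonyl plane, which should slow E1cB elimination.

Step 14
Reactants: 26 (S)-4-benzyl-3-[(R)-3-{3,5-bis[(triisopropylsilyl)oxy]phenoxy}-2-{2,2-dimethyl-5-[(triisopropylsilyl)oxy]-2H-chromen-8-yl}propanoyl]oxazolidin-2-one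
Product: 28 (R)-3-{3,5-bis[(triisopropylsilyl)oxy]phenoxy}-2-{2,2-dimethyl-5-[(triisopropylsilyl)oxy]-2H-chromen-8-yl}propanoic acid, via peroxy acid 27 (not isolated)
Conditions: LiOH, H2O2, THF/H2O (3:1), 0 °C; then aq. Na2SO3; 1 M HCl to pH 3
Reagents that add atoms: hydrogen peroxide, OO
Why: Hydroperoxide cleavage of the Evans imide attacks the exocyclic carbonyl selectively, and at 0 °C the medium should be too weakly basic to epimerise C3 or strip the aryl TIPS ethers; sulfite reduces peracid 27 in the quench.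

Step 15
Reactants: 28 (R)-3-{3,5-bis[(triisopropylsilyl)oxy]phenoxy}-2-{2,2-dimethyl-5-[(triisopropylsilyl)oxy]-2H-chromen-8-yl}propanoic acid
Product: 30 (R)-3-{2,2-dimethyl-5-[(triisopropylsilyl)oxy]-2H-chromen-8-yl}-5,7-bis[(triisopropylsilyl)oxy]chroman-4-one, via mixed trifluoroacetic anhydride 29 (not isolated)
Conditions: (CF3CO)2O (2 equiv), CH2Cl2, 0 °C to rt
Reagents that add atoms: none
Why: Intramolecular Friedel–Crafts acylation through the mixed anhydride closes the six-membered ring C at either of the two equivalent positions ortho to the ether oxygen of ring A, each activated by three oxygens, under conditions with no base to enolise C3.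

Step 16
Reactants: 30 (R)-3-{2,2-dimethyl-5-[(triisopropylsilyl)oxy]-2H-chromen-8-yl}-5,7-bis[(triisopropylsilyl)oxy]chroman-4-one
Product: 31 (R)-5,7-dihydroxy-3-(5-hydroxy-2,2-dimethyl-2H-chromen-8-yl)chroman-4-one
Conditions: Bu4NF (3.3 equiv), AcOH (3.3 equiv), THF, 0 °C
Reagents that add atoms: none
Why: Fluoride-mediated cleavage of the three aryl silyl ethers, with acetic acid buffering the phenoxides so that the α-aryl ketone centre should not be enolised.

**Compound list**

1 | propane-1,3-diol | OCCCO | starting material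
2 | 3-[(tert-butyldimethylsilyl)oxy]propan-1-ol | OCCCO[Si](C)(C)C(C)(C)C | intermediate
3 | 3-[(tert-butyldimethylsilyl)oxy]propanal | O=CCCO[Si](C)(C)C(C)(C)C | intermediate
4 | (E)-6-[(tert-butyldimethylsilyl)oxy]hex-3-en-2-one | CC(=O)/C=C/CCO[Si](C)(C)C(C)(C)C | intermediate
5 | (E)-8-[(tert-butyldimethylsilyl)oxy]-1,1,1-trifluorooct-5-ene-2,4-dione (not isolated) | FC(F)(F)C(=O)CC(=O)/C=C/CCO[Si](C)(C)C(C)(C)C | intermediate
6 | (E)-6-[(tert-butyldimethylsilyl)oxy]-1-diazohex-3-en-2-one | [N-]=[N+]=CC(=O)/C=C/CCO[Si](C)(C)C(C)(C)C | intermediate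
7 | ethyl 4-methylpent-3-enoate | CCOC(=O)CC=C(C)C | starting material
8 | lithium 1,1-dibromo-5-methylhexa-1,4-dien-2-olate (not isolated) | [Li+].[O-]C(CC=C(C)C)=C(Br)Br | intermediate
9 | lithium 5-methylhex-4-en-1-yn-1-olate (not isolated) | [Li+].[O-]C#CCC=C(C)C | intermediate
10 | triisopropyl[(5-methylhex-4-en-1-yn-1-yl)oxy]silane | CC(C)=CCC#CO[Si](C(C)C)(C(C)C)C(C)C | intermediate
11 | (E)-6-[(tert-butyldimethylsilyl)oxy]hexa-1,3-dien-1-one (vinylketene, not isolated) | O=C=C/C=C/CCO[Si](C)(C)C(C)(C)C | intermediate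
12 | 4-{(E)-4-[(tert-butyldimethylsilyl)oxy]but-1-en-1-yl}-2-(3-methylbut-2-en-1-yl)-3-[(triisopropylsilyl)oxy]cyclobut-2-en-1-one (racemic, not isolated) | O=C1C(CC=C(C)C)=C(O[Si](C(C)C)(C(C)C)C(C)C)C1/C=C/CCO[Si](C)(C)C(C)(C)C | intermediate
13 | (3E,5E)-8-[(tert-butyldimethylsilyl)oxy]-2-(3-methylbut-2-en-1-yl)-3-[(triisopropylsilyl)oxy]octa-1,3,5-trien-1-one (ketene carbon and C5 cis across C3=C4, not isolated) | O=C=C(CC=C(C)C)/C(O[Si](C(C)C)(C(C)C)C(C)C)=C\C=C\CCO[Si](C)(C)C(C)(C)C | intermediate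
14 | 6-{2-[(tert-butyldimethylsilyl)oxy]ethyl}-2-(3-methylbut-2-en-1-yl)-3-[(triisopropylsilyl)oxy]cyclohexa-2,4-dien-1-one (racemic, not isolated) | O=C1C(CC=C(C)C)=C(O[Si](C(C)C)(C(C)C)C(C)C)C=CC1CCO[Si](C)(C)C(C)(C)C | intermediate
15 | 6-{2-[(tert-butyldimethylsilyl)oxy]ethyl}-2-(3-methylbut-2-en-1-yl)-3-[(triisopropylsilyl)oxy]phenol | Oc1c(CC=C(C)C)c(O[Si](C(C)C)(C(C)C)C(C)C)ccc1CCO[Si](C)(C)C(C)(C)C | intermediate
16 | 8-{2-[(tert-butyldimethylsilyl)oxy]ethyl}-2,2-dimethyl-5-[(triisopropylsilyl)oxy]-2H-chromene | CC1(C)C=Cc2c(O[Si](C(C)C)(C(C)C)C(C)C)ccc(CCO[Si](C)(C)C(C)(C)C)c2O1 | intermediate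
17 | 2-{2,2-dimethyl-5-[(triisopropylsilyl)oxy]-2H-chromen-8-yl}ethan-1-ol | CC1(C)C=Cc2c(O[Si](C(C)C)(C(C)C)C(C)C)ccc(CCO)c2O1 | intermediate
18 | 2-{2,2-dimethyl-5-[(triisopropylsilyl)oxy]-2H-chromen-8-yl}acetaldehyde (not isolated) | CC1(C)C=Cc2c(O[Si](C(C)C)(C(C)C)C(C)C)ccc(CC=O)c2O1 | intermediate
19 | 2-{2,2-dimethyl-5-[(triisopropylsilyl)oxy]-2H-chromen-8-yl}acetic acid | CC1(C)C=Cc2c(O[Si](C(C)C)(C(C)C)C(C)C)ccc(CC(=O)O)c2O1 | intermediate
20 | 2-{2,2-dimethyl-5-[(triisopropylsilyl)oxy]-2H-chromen-8-yl}acetic pivalic anhydride (not isolated) | CC1(C)C=Cc2c(O[Si](C(C)C)(C(C)C)C(C)C)ccc(CC(=O)OC(=O)C(C)(C)C)c2O1 | intermediate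
21 | (S)-4-benzyl-3-(2-{2,2-dimethyl-5-[(triisopropylsilyl)oxy]-2H-chromen-8-yl}acetyl)oxazolidin-2-one | CC1(C)C=Cc2c(O[Si](C(C)C)(C(C)C)C(C)C)ccc(CC(=O)N3[C@@H](Cc4ccccc4)COC3=O)c2O1 | intermediate
22 | trichlorotitanium (Z)-enolate of 21 (not isolated) | CC1(C)C=Cc2c(O[Si](C(C)C)(C(C)C)C(C)C)ccc(/C=C(\O[Ti](Cl)(Cl)Cl)N3[C@@H](Cc4ccccc4)COC3=O)c2O1 | intermediate
23 | (S)-4-benzyl-3-[(R)-2-{2,2-dimethyl-5-[(triisopropylsilyl)oxy]-2H-chromen-8-yl}-3-hydroxypropanoyl]oxazolidin-2-one | CC1(C)C=Cc2c(O[Si](C(C)C)(C(C)C)C(C)C)ccc([C@H](CO)C(=O)N3[C@@H](Cc4ccccc4)COC3=O)c2O1 | intermediate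
24 | phloroglucinol (benzene-1,3,5-triol) | Oc1cc(O)cc(O)c1 | starting material
25 | 3,5-bis[(triisopropylsilyl)oxy]phenol | Oc1cc(O[Si](C(C)C)(C(C)C)C(C)C)cc(O[Si](C(C)C)(C(C)C)C(C)C)c1 | intermediate
26 | (S)-4-benzyl-3-[(R)-3-{3,5-bis[(triisopropylsilyl)oxy]phenoxy}-2-{2,2-dimethyl-5-[(triisopropylsilyl)oxy]-2H-chromen-8-yl}propanoyl]oxazolidin-2-one | CC1(C)C=Cc2c(O[Si](C(C)C)(C(C)C)C(C)C)ccc([C@H](COc3cc(O[Si](C(C)C)(C(C)C)C(C)C)cc(O[Si](C(C)C)(C(C)C)C(C)C)c3)C(=O)N4[C@@H](Cc5ccccc5)COC4=O)c2O1 | intermediate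
27 | (R)-3-{3,5-bis[(triisopropylsilyl)oxy]phenoxy}-2-{2,2-dimethyl-5-[(triisopropylsilyl)oxy]-2H-chromen-8-yl}propaneperoxoic acid (not isolated) | CC1(C)C=Cc2c(O[Si](C(C)C)(C(C)C)C(C)C)ccc([C@H](COc3cc(O[Si](C(C)C)(C(C)C)C(C)C)cc(O[Si](C(C)C)(C(C)C)C(C)C)c3)C(=O)OO)c2O1 | intermediate
28 | (R)-3-{3,5-bis[(triisopropylsilyl)oxy]phenoxy}-2-{2,2-dimethyl-5-[(triisopropylsilyl)oxy]-2H-chromen-8-yl}propanoic acid | CC1(C)C=Cc2c(O[Si](C(C)C)(C(C)C)C(C)C)ccc([C@H](COc3cc(O[Si](C(C)C)(C(C)C)C(C)C)cc(O[Si](C(C)C)(C(C)C)C(C)C)c3)C(=O)O)c2O1 | intermediate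
29 | mixed anhydride of 28 with trifluoroacetic acid (not isolated) | CC1(C)C=Cc2c(O[Si](C(C)C)(C(C)C)C(C)C)ccc([C@H](COc3cc(O[Si](C(C)C)(C(C)C)C(C)C)cc(O[Si](C(C)C)(C(C)C)C(C)C)c3)C(=O)OC(=O)C(F)(F)F)c2O1 | intermediate
30 | (R)-3-{2,2-dimethyl-5-[(triisopropylsilyl)oxy]-2H-chromen-8-yl}-5,7-bis[(triisopropylsilyl)oxy]chroman-4-one | CC1(C)C=Cc2c(O[Si](C(C)C)(C(C)C)C(C)C)ccc([C@@H]3COc4cc(O[Si](C(C)C)(C(C)C)C(C)C)cc(O[Si](C(C)C)(C(C)C)C(C)C)c4C3=O)c2O1 | intermediate
31 | (R)-5,7-dihydroxy-3-(5-hydroxy-2,2-dimethyl-2H-chromen-8-yl)chroman-4-one | CC1(C)C=Cc2c(O)ccc([C@@H]3COc4cc(O)cc(O)c4C3=O)c2O1 | target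

**Count and risks**

Total step count: 16. Longest linear sequence: 14 steps (steps 1–4, 6–11 and 13–16, from propane-1,3-diol).

The three steps most likely to fail:

Step 6 (key step). The transient vinylketene may be lost by dimerisation or by reaction with adventitious nucleophiles before the alkyne traps it, and prolonged short-wavelength irradiation may degrade the siloxyalkyne or the phenol as it accumulates. The fallback separates ketene generation from ring formation. It sets out from 6 (together with ester 7, by way of ynolate 9) and comes back at 15. C-Silylation of 6 with i-Pr3SiOTf and i-Pr2NEt should give (E)-6-[(tert-butyldimethylsilyl)oxy]-1-diazo-1-(triisopropylsilyl)hex-3-en-2-one F1. Its photochemical Wolff rearrangement at 300 nm in benzene should give the stable, isolable (E)-6-[(tert-butyldimethylsilyl)oxy]-2-(triisopropylsilyl)hexa-1,3-dien-1-one F2. In the dark, F2 is combined in THF with lithium ynolate 9, made from 7 as in step 5 but without the silyl chloride. C-Acylation of the ynolate by the silylketene and 6π electrocyclisation should lead to 6-{2-[(tert-butyldimethylsilyl)oxy]ethyl}-2-(3-methylbut-2-en-1-yl)-4-(triisopropylsilyl)benzene-1,3-diol F3 as its lithium 3-phenoxide (not isolated). A 1,3-Brook shift then moves the silyl group from C5' to O4', and protonation on work-up gives 15 with the same bonds formed and the same oxygen differentiation.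

Step 11. Formaldehyde activated by TiCl4 may attack the electron-rich chromene olefin (Prins reaction) or C5' of ring B (hydroxymethylation or chloromethylation) once the enolate is consumed, and HCl from the titanium reagent may oligomerise the chromene. The fallback uses no strong Lewis acid and also bypasses the Mitsunobu step with its risk of β-elimination. It sets out from 21 and 25 and comes back at 26. Phenol 25 is alkylated with ClCH2SMe (NaH, NaI, DMF, 0 °C) to {[3,5-bis(triisopropylsilyloxy)phenoxy]methyl}(methyl)sulfane F4. Treatment with SO2Cl2 in CH2Cl2 at −78 °C in the presence of cyclohexene converts it into 1-(chloromethoxy)-3,5-bis[(triisopropylsilyl)oxy]benzene F5. Imide 21 is deprotonated with NaN(SiMe3)2 in THF at −78 °C to the sodium (Z)-enolate of 21 F6. SN2 alkylation of F6 by the α-chloro ether F5, on the face opposite the benzyl group as in Evans alkylations with alkoxymethyl chlorides, should give 26 with the (R) configuration at C3.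

Step 15. Acid-promoted enolisation of the newly formed α-aryl ketone, or ketene formation from the mixed anhydride, may erode the configuration at C3 during ring closure. The fallback restores it by dynamic kinetic resolution. It sets out from 30 of reduced enantiomeric purity and comes back at 30. Noyori transfer hydrogenation with RuCl(p-cymene)[(R,R)-TsDPEN] in HCO2H/Et3N at rt reduces the ketone while the two ketone antipodes interconvert by enolisation. With the usual sense of induction for benzo-fused ketones it should funnel both into the cis alcohol (3R,4R)-3-{2,2-dimethyl-5-[(triisopropylsilyl)oxy]-2H-chromen-8-yl}-5,7-bis[(triisopropylsilyl)oxy]chroman-4-ol F7. Oxidation with Dess–Martin periodinane buffered with NaHCO3 in CH2Cl2 at 0 °C should return 30 as the (R)-ketone without a base or acid strong enough to enolise it.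

**Further compounds**

F1 | step 6 | (E)-6-[(tert-butyldimethylsilyl)oxy]-1-diazo-1-(triisopropylsilyl)hex-3-en-2-one | [N-]=[N+]=C([Si](C(C)C)(C(C)C)C(C)C)C(=O)/C=C/CCO[Si](C)(C)C(C)(C)C
F2 | step 6 | (E)-6-[(tert-butyldimethylsilyl)oxy]-2-(triisopropylsilyl)hexa-1,3-dien-1-one | O=C=C([Si](C(C)C)(C(C)C)C(C)C)/C=C/CCO[Si](C)(C)C(C)(C)C
F3 | step 6 | 6-{2-[(tert-butyldimethylsilyl)oxy]ethyl}-2-(3-methylbut-2-en-1-yl)-4-(triisopropylsilyl)benzene-1,3-diol (formed as its lithium 3-phenoxide, not isolated) | Oc1c(CC=C(C)C)c(O)c([Si](C(C)C)(C(C)C)C(C)C)cc1CCO[Si](C)(C)C(C)(C)C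
F4 | step 11 | {[3,5-bis(triisopropylsilyloxy)phenoxy]methyl}(methyl)sulfane | CSCOc1cc(O[Si](C(C)C)(C(C)C)C(C)C)cc(O[Si](C(C)C)(C(C)C)C(C)C)c1
F5 | step 11 | 1-(chloromethoxy)-3,5-bis[(triisopropylsilyl)oxy]benzene | ClCOc1cc(O[Si](C(C)C)(C(C)C)C(C)C)cc(O[Si](C(C)C)(C(C)C)C(C)C)c1
F6 | step 11 | sodium (Z)-enolate of 21 (not isolated) | CC1(C)C=Cc2c(O[Si](C(C)C)(C(C)C)C(C)C)ccc(/C=C(\[O-])N3[C@@H](Cc4ccccc4)COC3=O)c2O1.[Na+]
F7 | step 15 | (3R,4R)-3-{2,2-dimethyl-5-[(triisopropylsilyl)oxy]-2H-chromen-8-yl}-5,7-bis[(triisopropylsilyl)oxy]chroman-4-ol | CC1(C)C=Cc2c(O[Si](C(C)C)(C(C)C)C(C)C)ccc([C@@H]3COc4cc(O[Si](C(C)C)(C(C)C)C(C)C)cc(O[Si](C(C)C)(C(C)C)C(C)C)c4[C@@H]3O)c2O1
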